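## Retrosynthetic overview

1. The target is reached from a fully silyl-protected C30 precursor by pivalate removal, allylic oxidation to the enal and global desilylation; the enal geometry is already fixed before the fragments are joined.
2. Key disconnection: the CH2–C(Me)= bond of the side chain, made late by a B-alkyl Suzuki–Miyaura coupling of a C16 vinylcyclohexane core with a C14 (E)-vinyl iodide that carries the 5R silyloxy centre.
3. Core: the tetrasubstituted exocyclic alkene comes from 1,4-hydroboration of a 1,3-diene built on a ring enol triflate. The three ring stereocentres come from a copper-catalysed asymmetric conjugate addition to benzoquinone monoketal, two anti-selective enolate C–C bond formations (methyl, then vinyl) and a face-selective methylcerium addition.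
4. Side chain: zirconium-catalysed carboalumination and oxirane opening (E-trisubstituted alkene), propynyl addition, oxidation, asymmetric transfer hydrogenation (5R), then hydrozirconation–iodination.
5. Ring order: the only ring is the six-membered carbocycle of phenol, dearomatised in step 1; no later step forms a ring.

Assumption: the SMILES is read as (2E)-2-[(2R,3S,4S)-cyclohexylidene]propanal with a (3E,5R,7E) side chain; donors of two or more carbons are numbered as starting materials, while one-carbon donors, heteroatom sources and protecting-group reagents are given as reagents.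

## Route

**Core fragment (steps 1–12)**

Step 1
Reactants: 1 phenol
Product: 3 4,4-dimethoxycyclohexa-2,5-dien-1-one, via 4-methoxyphenol 2 (not isolated)
Conditions: PhI(OAc)2 (2.2 equiv), MeOH, 0 °C to rt
Reagents that add atoms: methanol, CO
Why: Hypervalent-iodine oxidative dearomatisation: para-methoxylation gives 2, and a second oxidation in methanol traps the cation as the quinone monoketal; no stereocentre is formed.

Step 2
Reactants: 4 3-iodopropan-1-ol
Product: 5 tert-butyl(3-iodopropoxy)dimethylsilane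
Conditions: TBSCl, imidazole, CH2Cl2, 0 °C to rt
Reagents that add atoms: tert-butyldimethylsilyl chloride, CC(C)(C)[Si](C)(C)Cl
Why: Standard silyl ether protection of a primary alcohol; no stereocentre.

Step 3
Reactants: 3 4,4-dimethoxycyclohexa-2,5-dien-1-one; 5 tert-butyl(3-iodopropoxy)dimethylsilane
Product: 7 (5S)-5-[3-(tert-butyldimethylsilyloxy)propyl]-4,4-dimethoxycyclohex-2-en-1-one, via dialkylzinc 6 (not isolated)
Conditions: 5, Et2Zn (neat), cat. copper monoiodide, 50 °C, volatiles removed; then 3, Cu(OTf)2 (2 mol %), (R,S,S)-phosphoramidite [O,O′-(R)-binaphthyl-2,2′-diyl N,N-bis((S)-1-phenylethyl)phosphoramidite] (4 mol %), toluene, −25 °C; aq. NH4Cl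
Reagents that add atoms: none
Why: Iodine–zinc exchange gives the salt-free dialkylzinc, and a copper–phosphoramidite asymmetric conjugate addition desymmetrises the dienone; the ligand (the antipode of the one that gives (S)-3-ethylcyclohexanone, chosen by analogy) selects the enone face that makes C-5 S.

Step 4
Reactants: 7 (5S)-5-[3-(tert-butyldimethylsilyloxy)propyl]-4,4-dimethoxycyclohex-2-en-1-one
Product: 9 (5S,6S)-5-[3-(tert-butyldimethylsilyloxy)propyl]-4,4-dimethoxy-6-methylcyclohex-2-en-1-one (major trans epimer), via lithium dienolate 8 (not isolated)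
Conditions: LiN(i-Pr)2, THF, −78 °C; MeI, −78 to −20 °C
Reagents that add atoms: iodomethane, CI
Why: Kinetic enolate alkylation: only C-6 can be deprotonated because the other α-carbon is vinylic, and methyl enters anti to the C-5 chain (this centre is re-planarised in step 5, so the epimer ratio does not matter).

Step 5
Reactants: 9 (5S,6S)-5-[3-(tert-butyldimethylsilyloxy)propyl]-4,4-dimethoxy-6-methylcyclohex-2-en-1-one; 10 bromoethene
Product: 12 (5S,6S)-5-[3-(tert-butyldimethylsilyloxy)propyl]-6-ethenyl-4,4-dimethoxy-6-methylcyclohex-2-en-1-one, via lithium dienolate 11 (not isolated)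
Conditions: LiN(SiMe3)2, THF, −78 to 0 °C; 10, Pd2(dba)3 (2.5 mol %), P(t-Bu)3 (6 mol %), toluene, 50 °C
Reagents that add atoms: none
Why: Palladium-catalysed α-vinylation of a ketone enolate: palladium binds and reductively eliminates on the enolate face anti to the pseudo-axial C-5 chain, so vinyl ends trans to the chain (methyl cis) and the quaternary C-6 is S.

Step 6
Reactants: 12 (5S,6S)-5-[3-(tert-butyldimethylsilyloxy)propyl]-6-ethenyl-4,4-dimethoxy-6-methylcyclohex-2-en-1-one
Product: 13 (1S,5S,6S)-5-[3-(tert-butyldimethylsilyloxy)propyl]-6-ethenyl-4,4-dimethoxy-1,6-dimethylcyclohex-2-en-1-ol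
Conditions: MeLi, CeCl3, THF, −78 °C; aq. NH4Cl
Reagents that add atoms: methyllithium, [Li]C
Why: Organocerium 1,2-addition to the hindered enone: methyl attacks the carbonyl face opposite the 1,3-related pseudo-axial C-5 chain, giving the 1S tertiary alcohol with OH cis to the C-6 methyl.

Step 7
Reactants: 13 (1S,5S,6S)-5-[3-(tert-butyldimethylsilyloxy)propyl]-6-ethenyl-4,4-dimethoxy-1,6-dimethylcyclohex-2-en-1-ol
Product: 14 (4S,5S,6S)-6-[3-(tert-butyldimethylsilyloxy)propyl]-5-ethenyl-4-hydroxy-4,5-dimethylcyclohex-2-en-1-one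
Conditions: 5% aq. oxalic acid, THF, rt
Reagents that add atoms: water, O
Why: Mild acid hydrolysis of the allylic dimethyl ketal unmasks the enone while the primary silyl ether and the tertiary alcohol survive; no stereocentre changes.

Step 8
Reactants: 14 (4S,5S,6S)-6-[3-(tert-butyldimethylsilyloxy)propyl]-5-ethenyl-4-hydroxy-4,5-dimethylcyclohex-2-en-1-one
Product: 15 (4S,5S,6S)-6-[3-(tert-butyldimethylsilyloxy)propyl]-5-ethenyl-4,5-dimethyl-4-(triethylsilyloxy)cyclohex-2-en-1-one
Conditions: TESOTf, 2,6-lutidine, CH2Cl2, −78 °C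
Reagents that add atoms: triethylsilyl trifluoromethanesulfonate, CC[Si](CC)(CC)OS(=O)(=O)C(F)(F)F
Why: Silyl triflate silylation of the hindered tertiary alcohol protects it from the bases and boranes used later.

Step 9
Reactants: 15 (4S,5S,6S)-6-[3-(tert-butyldimethylsilyloxy)propyl]-5-ethenyl-4,5-dimethyl-4-(triethylsilyloxy)cyclohex-2-en-1-one
Product: 17 (4S,5S,6S)-6-[3-(tert-butyldimethylsilyloxy)propyl]-5-ethenyl-4,5-dimethyl-4-(triethylsilyloxy)cyclohex-1-en-1-yl trifluoromethanesulfonate, via lithium enolate 16 (not isolated)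
Conditions: LiBH(s-Bu)3, THF, −78 °C; PhNTf2, −78 to 0 °C
Reagents that add atoms: N-phenylbis(trifluoromethanesulfonimide), O=S(=O)(N(c1ccccc1)S(=O)(=O)C(F)(F)F)C(F)(F)F
Why: Conjugate (1,4) hydride reduction forms the enolate regiospecifically on the CH2 side, away from the branched C-6, and O-triflation fixes it as the enol triflate; stereocentres are untouched.

Step 10
Reactants: 17 (4S,5S,6S)-6-[3-(tert-butyldimethylsilyloxy)propyl]-5-ethenyl-4,5-dimethyl-4-(triethylsilyloxy)cyclohex-1-en-1-yl trifluoromethanesulfonate; 18 prop-1-en-2-ylmagnesium bromide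
Product: 20 (4S,5S,6R)-6-[3-(tert-butyldimethylsilyloxy)propyl]-5-ethenyl-4,5-dimethyl-1-(prop-1-en-2-yl)-4-(triethylsilyloxy)cyclohex-1-ene, via isopropenylzinc chloride 19 (not isolated)
Conditions: 18, ZnCl2, THF, 0 °C; then 17, Pd(PPh3)4 (5 mol %), THF, 50 °C
Reagents that add atoms: none
Why: Negishi cross-coupling of the enol triflate with the alkenylzinc reagent gives the 1,3-diene; no stereocentre is formed (the C-6 descriptor changes only through priority rules).

Step 11
Reactants: 20 (4S,5S,6R)-6-[3-(tert-butyldimethylsilyloxy)propyl]-5-ethenyl-4,5-dimethyl-1-(prop-1-en-2-yl)-4-(triethylsilyloxy)cyclohex-1-ene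
Product: 22 (2E)-2-[(2R,3S,4S)-2-[3-(tert-butyldimethylsilyloxy)propyl]-3-ethenyl-3,4-dimethyl-4-(triethylsilyloxy)cyclohexylidene]propan-1-ol, via allylboronate 21 (not isolated)
Conditions: HBpin, Ni(cod)2 (5 mol %), PCy3 (5 mol %), toluene, rt; then H2O2, aq. NaOH, THF, 0 °C
Reagents that add atoms: hydrogen peroxide, OO
Why: Nickel-catalysed 1,4-hydroboration of the s-cis-bound diene puts H on the ring CH and boron on the terminal CH2 with the two former diene termini cis, so after stereoretentive oxidation CH2OH is cis to the ring CH2 and the methyl cis to C-2 (2E).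

Step 12
Reactants: 22 (2E)-2-[(2R,3S,4S)-2-[3-(tert-butyldimethylsilyloxy)propyl]-3-ethenyl-3,4-dimethyl-4-(triethylsilyloxy)cyclohexylidene]propan-1-ol
Product: 23 (2E)-2-[(2R,3S,4S)-2-[3-(tert-butyldimethylsilyloxy)propyl]-3-ethenyl-3,4-dimethyl-4-(triethylsilyloxy)cyclohexylidene]propyl 2,2-dimethylpropanoate
Conditions: t-BuCOCl, pyridine, cat. DMAP, CH2Cl2, 0 °C to rt
Reagents that add atoms: pivaloyl chloride, CC(C)(C)C(=O)Cl
Why: Acylation masks the allylic alcohol as an ester that tolerates the borane coupling and can be removed in the presence of silyl ethers.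

**Side-chain fragment (steps 13–20)**

Step 13
Reactants: 24 5-bromo-2-methylpent-2-ene; 25 lithium acetylide–ethane-1,2-diamine complex
Product: 26 6-methylhept-5-en-1-yne
Conditions: DMSO, 10 °C to rt
Reagents that add atoms: none
Why: SN2 alkylation of acetylide by the primary bromide.

Step 14
Reactants: 26 6-methylhept-5-en-1-yne; 27 oxirane
Product: 30 (3E)-4,8-dimethylnona-3,7-dien-1-ol, via alkenylalane 28 (not isolated), via lithium alanate 29 (not isolated)
Conditions: Me3Al (2 equiv), Cp2ZrCl2 (0.25 equiv), CH2Cl2, rt; volatiles removed, hexane; n-BuLi, −78 to 0 °C; 27, THF, −78 to 0 °C; 1 M HCl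
Reagents that add atoms: trimethylaluminium, C[Al](C)C
Why: Negishi zirconium-catalysed carboalumination adds methyl and aluminium syn across the alkyne to give the E-alkenylalane, and its alanate opens oxirane with retention of the alkene geometry.

Step 15
Reactants: 30 (3E)-4,8-dimethylnona-3,7-dien-1-ol
Product: 31 (3E)-4,8-dimethylnona-3,7-dienal
Conditions: Dess–Martin periodinane, NaHCO3, CH2Cl2, 0 °C; used crude
Reagents that add atoms: none
Why: Buffered hypervalent-iodine oxidation gives the β,γ-unsaturated aldehyde without moving the alkene into conjugation.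

Step 16
Reactants: 31 (3E)-4,8-dimethylnona-3,7-dienal; 32 prop-1-yn-1-ylmagnesium bromide
Product: 33 rac-(6E)-7,11-dimethyldodeca-6,10-dien-2-yn-4-ol
Conditions: THF, −78 °C; aq. NH4Cl
Reagents that add atoms: none
Why: Grignard 1,2-addition is fast at −78 °C, so enolisation of the sensitive aldehyde does not compete; the racemic carbinol is corrected in steps 17 and 18.

Step 17
Reactants: 33 rac-(6E)-7,11-dimethyldodeca-6,10-dien-2-yn-4-ol
Product: 34 (6E)-7,11-dimethyldodeca-6,10-dien-2-yn-4-one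
Conditions: activated MnO2, CH2Cl2, rt
Reagents that add atoms: none
Why: Neutral heterogeneous oxidation of the propargylic alcohol gives the ynone without base that could conjugate the skipped alkene.

Step 18
Reactants: 34 (6E)-7,11-dimethyldodeca-6,10-dien-2-yn-4-one
Product: 35 (4R,6E)-7,11-dimethyldodeca-6,10-dien-2-yn-4-ol
Conditions: Ru(p-cymene)[(R,R)-TsNCH(Ph)CH(Ph)NH] (1 mol %), i-PrOH, rt
Reagents that add atoms: none
Why: Noyori asymmetric transfer hydrogenation under base-free conditions: the (R,R) catalyst, with the alkynyl group in the aryl-type position, delivers hydride to the face that gives the 4R alcohol.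

Step 19
Reactants: 35 (4R,6E)-7,11-dimethyldodeca-6,10-dien-2-yn-4-ol
Product: 36 tert-butyl{[(4R,6E)-7,11-dimethyldodeca-6,10-dien-2-yn-4-yl]oxy}dimethylsilane
Conditions: TBSCl, imidazole, DMF, rt
Reagents that add atoms: tert-butyldimethylsilyl chloride, CC(C)(C)[Si](C)(C)Cl
Why: Silyl ether protection; the bulky ether also steers the next step.

Step 20
Reactants: 36 tert-butyl{[(4R,6E)-7,11-dimethyldodeca-6,10-dien-2-yn-4-yl]oxy}dimethylsilane
Product: 38 tert-butyl{[(2E,4R,6E)-2-iodo-7,11-dimethyldodeca-2,6,10-trien-4-yl]oxy}dimethylsilane, via alkenylzirconocene 37 (not isolated)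
Conditions: Cp2Zr(H)Cl (1.5 equiv), THF, rt to 40 °C; I2, 0 °C
Reagents that add atoms: iodine, II
Why: Schwartz hydrozirconation adds H and Zr syn with zirconium on the less hindered methyl-bearing alkyne carbon, and iodinolysis with retention gives the E-vinyl iodide; the trisubstituted alkenes are inert.

**Fragment coupling and end game (steps 21–24)**

Step 21
Reactants: 23 (2E)-2-[(2R,3S,4S)-2-[3-(tert-butyldimethylsilyloxy)propyl]-3-ethenyl-3,4-dimethyl-4-(triethylsilyloxy)cyclohexylidene]propyl 2,2-dimethylpropanoate; 38 tert-butyl{[(2E,4R,6E)-2-iodo-7,11-dimethyldodeca-2,6,10-trien-4-yl]oxy}dimethylsilane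
Product: 40 (2E)-2-[(2R,3S,4S)-2-[3-(tert-butyldimethylsilyloxy)propyl]-3-[(3E,5R,7E)-5-(tert-butyldimethylsilyloxy)-3,8,12-trimethyltrideca-3,7,11-trien-1-yl]-3,4-dimethyl-4-(triethylsilyloxy)cyclohexylidene]propyl 2,2-dimethylpropanoate, via alkylborane 39 (not isolated)
Conditions: 23, 9-BBN-H, THF, rt to 40 °C; then 38, Pd(dppf)Cl2 (5 mol %), AsPh3, Cs2CO3, DMF/THF/H2O, rt
Reagents that add atoms: none
Why: B-alkyl Suzuki–Miyaura coupling: 9-BBN-H hydroborates only the monosubstituted vinyl group (anti-Markovnikov), and the alkylborane couples with the vinyl iodide with retention of E geometry, joining the C16 core and the C14 side chain.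

Step 22
Reactants: 40 the coupled pivalate
Product: 41 (2E)-2-[(2R,3S,4S)-2-[3-(tert-butyldimethylsilyloxy)propyl]-3-[(3E,5R,7E)-5-(tert-butyldimethylsilyloxy)-3,8,12-trimethyltrideca-3,7,11-trien-1-yl]-3,4-dimethyl-4-(triethylsilyloxy)cyclohexylidene]propan-1-ol
Conditions: i-Bu2AlH (2.2 equiv), CH2Cl2, −78 °C; aq. potassium sodium tartrate
Reagents that add atoms: none
Why: Reductive cleavage of the pivalate frees only the primary allylic alcohol; silyl ethers and alkenes are untouched.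

Step 23
Reactants: 41 the allylic alcohol
Product: 42 (2E)-2-[(2R,3S,4S)-2-[3-(tert-butyldimethylsilyloxy)propyl]-3-[(3E,5R,7E)-5-(tert-butyldimethylsilyloxy)-3,8,12-trimethyltrideca-3,7,11-trien-1-yl]-3,4-dimethyl-4-(triethylsilyloxy)cyclohexylidene]propanal
Conditions: activated MnO2, CH2Cl2, rt
Reagents that add atoms: none
Why: Allylic oxidation under neutral conditions touches only the free allylic alcohol and keeps the geometry of the tetrasubstituted alkene.

Step 24
Reactants: 42 the protected enal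
Product: 43 (2E)-2-[(2R,3S,4S)-4-hydroxy-3-[(3E,5R,7E)-5-hydroxy-3,8,12-trimethyltrideca-3,7,11-trien-1-yl]-2-(3-hydroxypropyl)-3,4-dimethylcyclohexylidene]propanal (CNP0417035.1)
Conditions: HF·pyridine, pyridine, THF, 0 °C to rt
Reagents that add atoms: none
Why: Buffered fluoride desilylation removes both TBS ethers and the tertiary TES ether without isomerising the enal or ionising the allylic alcohol.

## Compound list

1 | phenol | Oc1ccccc1 | starting material
2 | 4-methoxyphenol | COc1ccc(O)cc1 | intermediate (not isolated)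
3 | 4,4-dimethoxycyclohexa-2,5-dien-1-one | COC1(OC)C=CC(=O)C=C1 | intermediate
4 | 3-iodopropan-1-ol | OCCCI | starting material
5 | tert-butyl(3-iodopropoxy)dimethylsilane | CC(C)(C)[Si](C)(C)OCCCI | intermediate
6 | bis[3-(tert-butyldimethylsilyloxy)propyl]zinc | CC(C)(C)[Si](C)(C)OCCC[Zn]CCCO[Si](C)(C)C(C)(C)C | intermediate (not isolated)
7 | (5S)-5-[3-(tert-butyldimethylsilyloxy)propyl]-4,4-dimethoxycyclohex-2-en-1-one | C1[C@H](CCCO[Si](C)(C)C(C)(C)C)C(OC)(OC)C=CC1=O | intermediate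
8 | lithium (3S)-3-[3-(tert-butyldimethylsilyloxy)propyl]-4,4-dimethoxycyclohexa-1,5-dien-1-olate | [Li]OC1=C[C@H](CCCO[Si](C)(C)C(C)(C)C)C(OC)(OC)C=C1 | intermediate (not isolated)
9 | (5S,6S)-5-[3-(tert-butyldimethylsilyloxy)propyl]-4,4-dimethoxy-6-methylcyclohex-2-en-1-one | C[C@H]1[C@H](CCCO[Si](C)(C)C(C)(C)C)C(OC)(OC)C=CC1=O | intermediate
10 | bromoethene | C=CBr | starting material
11 | lithium (3S)-3-[3-(tert-butyldimethylsilyloxy)propyl]-4,4-dimethoxy-2-methylcyclohexa-1,5-dien-1-olate | [Li]OC1=C(C)[C@H](CCCO[Si](C)(C)C(C)(C)C)C(OC)(OC)C=C1 | intermediate (not isolated)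
12 | (5S,6S)-5-[3-(tert-butyldimethylsilyloxy)propyl]-6-ethenyl-4,4-dimethoxy-6-methylcyclohex-2-en-1-one | C=C[C@@]1(C)[C@H](CCCO[Si](C)(C)C(C)(C)C)C(OC)(OC)C=CC1=O | intermediate
13 | (1S,5S,6S)-5-[3-(tert-butyldimethylsilyloxy)propyl]-6-ethenyl-4,4-dimethoxy-1,6-dimethylcyclohex-2-en-1-ol | C=C[C@@]1(C)[C@H](CCCO[Si](C)(C)C(C)(C)C)C(OC)(OC)C=C[C@]1(C)O | intermediate
14 | (4S,5S,6S)-6-[3-(tert-butyldimethylsilyloxy)propyl]-5-ethenyl-4-hydroxy-4,5-dimethylcyclohex-2-en-1-one | C=C[C@@]1(C)[C@H](CCCO[Si](C)(C)C(C)(C)C)C(=O)C=C[C@]1(C)O | intermediate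
15 | (4S,5S,6S)-6-[3-(tert-butyldimethylsilyloxy)propyl]-5-ethenyl-4,5-dimethyl-4-(triethylsilyloxy)cyclohex-2-en-1-one | C=C[C@@]1(C)[C@H](CCCO[Si](C)(C)C(C)(C)C)C(=O)C=C[C@]1(C)O[Si](CC)(CC)CC | intermediate
16 | lithium (4S,5S,6S)-6-[3-(tert-butyldimethylsilyloxy)propyl]-5-ethenyl-4,5-dimethyl-4-(triethylsilyloxy)cyclohex-1-en-1-olate | C=C[C@@]1(C)[C@H](CCCO[Si](C)(C)C(C)(C)C)C(O[Li])=CC[C@]1(C)O[Si](CC)(CC)CC | intermediate (not isolated)
17 | (4S,5S,6S)-6-[3-(tert-butyldimethylsilyloxy)propyl]-5-ethenyl-4,5-dimethyl-4-(triethylsilyloxy)cyclohex-1-en-1-yl trifluoromethanesulfonate | C=C[C@@]1(C)[C@H](CCCO[Si](C)(C)C(C)(C)C)C(OS(=O)(=O)C(F)(F)F)=CC[C@]1(C)O[Si](CC)(CC)CC | intermediate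
18 | prop-1-en-2-ylmagnesium bromide | C=C(C)[Mg]Br | starting material
19 | chloro(prop-1-en-2-yl)zinc | C=C(C)[Zn]Cl | intermediate (not isolated)
20 | (4S,5S,6R)-6-[3-(tert-butyldimethylsilyloxy)propyl]-5-ethenyl-4,5-dimethyl-1-(prop-1-en-2-yl)-4-(triethylsilyloxy)cyclohex-1-ene | C=C[C@@]1(C)[C@H](CCCO[Si](C)(C)C(C)(C)C)C(C(C)=C)=CC[C@]1(C)O[Si](CC)(CC)CC | intermediate
21 | 2-{(2E)-2-[(2R,3S,4S)-2-[3-(tert-butyldimethylsilyloxy)propyl]-3-ethenyl-3,4-dimethyl-4-(triethylsilyloxy)cyclohexylidene]propyl}-4,4,5,5-tetramethyl-1,3,2-dioxaborolane | C=C[C@@]1(C)[C@H](CCCO[Si](C)(C)C(C)(C)C)/C(=C(\C)CB2OC(C)(C)C(C)(C)O2)CC[C@]1(C)O[Si](CC)(CC)CC | intermediate (not isolated)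
22 | (2E)-2-[(2R,3S,4S)-2-[3-(tert-butyldimethylsilyloxy)propyl]-3-ethenyl-3,4-dimethyl-4-(triethylsilyloxy)cyclohexylidene]propan-1-ol | C=C[C@@]1(C)[C@H](CCCO[Si](C)(C)C(C)(C)C)/C(=C(\C)CO)CC[C@]1(C)O[Si](CC)(CC)CC | intermediate
23 | (2E)-2-[(2R,3S,4S)-2-[3-(tert-butyldimethylsilyloxy)propyl]-3-ethenyl-3,4-dimethyl-4-(triethylsilyloxy)cyclohexylidene]propyl 2,2-dimethylpropanoate | C=C[C@@]1(C)[C@H](CCCO[Si](C)(C)C(C)(C)C)/C(=C(\C)COC(=O)C(C)(C)C)CC[C@]1(C)O[Si](CC)(CC)CC | intermediate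
24 | 5-bromo-2-methylpent-2-ene | CC(C)=CCCBr | starting material
25 | lithium acetylide–ethane-1,2-diamine complex | [Li]C#C.NCCN | starting material
26 | 6-methylhept-5-en-1-yne | CC(C)=CCCC#C | intermediate
27 | oxirane | C1CO1 | starting material
28 | [(1E)-2,6-dimethylhepta-1,5-dien-1-yl]dimethylalane | CC(C)=CCC/C(C)=C/[Al](C)C | intermediate (not isolated)
29 | lithium butyl[(1E)-2,6-dimethylhepta-1,5-dien-1-yl]dimethylaluminate | CC(C)=CCC/C(C)=C/[Al-](C)(C)CCCC.[Li+] | intermediate (not isolated)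
30 | (3E)-4,8-dimethylnona-3,7-dien-1-ol | CC(C)=CCC/C(C)=C/CCO | intermediate
31 | (3E)-4,8-dimethylnona-3,7-dienal | CC(C)=CCC/C(C)=C/CC=O | intermediate
32 | prop-1-yn-1-ylmagnesium bromide | CC#C[Mg]Br | starting material
33 | rac-(6E)-7,11-dimethyldodeca-6,10-dien-2-yn-4-ol | CC(C)=CCC/C(C)=C/CC(O)C#CC | intermediate
34 | (6E)-7,11-dimethyldodeca-6,10-dien-2-yn-4-one | CC(C)=CCC/C(C)=C/CC(=O)C#CC | intermediate
35 | (4R,6E)-7,11-dimethyldodeca-6,10-dien-2-yn-4-ol | CC(C)=CCC/C(C)=C/C[C@@H](O)C#CC | intermediate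
36 | tert-butyl{[(4R,6E)-7,11-dimethyldodeca-6,10-dien-2-yn-4-yl]oxy}dimethylsilane | CC(C)=CCC/C(C)=C/C[C@@H](O[Si](C)(C)C(C)(C)C)C#CC | intermediate
37 | chlorobis(cyclopentadienyl)[(2E,4R,6E)-4-(tert-butyldimethylsilyloxy)-7,11-dimethyldodeca-2,6,10-trien-2-yl]zirconium | CC(C)=CCC/C(C)=C/C[C@@H](O[Si](C)(C)C(C)(C)C)/C=C(\C)[Zr](Cl)(C1C=CC=C1)C1C=CC=C1 | intermediate (not isolated)
38 | tert-butyl{[(2E,4R,6E)-2-iodo-7,11-dimethyldodeca-2,6,10-trien-4-yl]oxy}dimethylsilane | CC(C)=CCC/C(C)=C/C[C@@H](O[Si](C)(C)C(C)(C)C)/C=C(\C)I | intermediate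
39 | (2E)-2-[(2R,3S,4S)-3-[2-(9-borabicyclo[3.3.1]nonan-9-yl)ethyl]-2-[3-(tert-butyldimethylsilyloxy)propyl]-3,4-dimethyl-4-(triethylsilyloxy)cyclohexylidene]propyl 2,2-dimethylpropanoate | C1CC2CCCC(C1)B2CC[C@@]3(C)[C@H](CCCO[Si](C)(C)C(C)(C)C)/C(=C(\C)COC(=O)C(C)(C)C)CC[C@]3(C)O[Si](CC)(CC)CC | intermediate (not isolated)
40 | (2E)-2-[(2R,3S,4S)-2-[3-(tert-butyldimethylsilyloxy)propyl]-3-[(3E,5R,7E)-5-(tert-butyldimethylsilyloxy)-3,8,12-trimethyltrideca-3,7,11-trien-1-yl]-3,4-dimethyl-4-(triethylsilyloxy)cyclohexylidene]propyl 2,2-dimethylpropanoate | CC(C)=CCC/C(C)=C/C[C@@H](O[Si](C)(C)C(C)(C)C)/C=C(\C)CC[C@@]1(C)[C@H](CCCO[Si](C)(C)C(C)(C)C)/C(=C(\C)COC(=O)C(C)(C)C)CC[C@]1(C)O[Si](CC)(CC)CC | intermediate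
41 | (2E)-2-[(2R,3S,4S)-2-[3-(tert-butyldimethylsilyloxy)propyl]-3-[(3E,5R,7E)-5-(tert-butyldimethylsilyloxy)-3,8,12-trimethyltrideca-3,7,11-trien-1-yl]-3,4-dimethyl-4-(triethylsilyloxy)cyclohexylidene]propan-1-ol | CC(C)=CCC/C(C)=C/C[C@@H](O[Si](C)(C)C(C)(C)C)/C=C(\C)CC[C@@]1(C)[C@H](CCCO[Si](C)(C)C(C)(C)C)/C(=C(\C)CO)CC[C@]1(C)O[Si](CC)(CC)CC | intermediate
42 | (2E)-2-[(2R,3S,4S)-2-[3-(tert-butyldimethylsilyloxy)propyl]-3-[(3E,5R,7E)-5-(tert-butyldimethylsilyloxy)-3,8,12-trimethyltrideca-3,7,11-trien-1-yl]-3,4-dimethyl-4-(triethylsilyloxy)cyclohexylidene]propanal | CC(C)=CCC/C(C)=C/C[C@@H](O[Si](C)(C)C(C)(C)C)/C=C(\C)CC[C@@]1(C)[C@H](CCCO[Si](C)(C)C(C)(C)C)/C(=C(\C)C=O)CC[C@]1(C)O[Si](CC)(CC)CC | intermediate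
43 | (2E)-2-[(2R,3S,4S)-4-hydroxy-3-[(3E,5R,7E)-5-hydroxy-3,8,12-trimethyltrideca-3,7,11-trien-1-yl]-2-(3-hydroxypropyl)-3,4-dimethylcyclohexylidene]propanal | CC(C)=CCC/C(C)=C/C[C@@H](O)/C=C(\C)CC[C@@]1(C)[C@H](CCCO)/C(=C(\C)C=O)CC[C@]1(C)O | target

## Step count and weak points

Total step count: 24. Longest linear sequence: 15 steps (1, 3–12, 21–24); the side-chain branch is 8 steps (13–20) and the reagent branch 1 step (2).

Steps most likely to fail, each with a fallback:

1. Step 3. The enantioselectivity and reactivity of a functionalised dialkylzinc on the quinone monoketal are uncertain. The fallback uses auxiliary control instead of catalyst control; it sets out from 3 and returns at 14. Acid-catalysed ketal exchange of 3 with (1R,2R)-1,2-diphenylethane-1,2-diol gives the C2-symmetric spiro-ketal dienone F1, whose two enone β-carbons each have diastereotopic faces. The Grignard reagent from 5, with catalytic CuBr·SMe2 and Me3SiCl, adds 1,4 to give the 6S adduct F2 after chromatographic removal of the minor diastereomer (the antipodal diol is used if induction runs the other way). F2 is taken through the conditions of steps 4, 5 and 6 to the methyl ketone F3, the vinyl ketone F4 and the tertiary alcohol F5. Aqueous acid hydrolysis of F5 releases the diol and gives 14.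

2. Step 5. The palladium-catalysed vinylation must create a quaternary carbon beside a branched centre and a ketal carbon. The fallback replaces cross-coupling by aldol and dehydration; it sets out from 9 and returns at 12. Enolate 11, generated from 9 with LiN(i-Pr)2, is added to acetaldehyde at −78 °C to give the aldol adduct F6 (new C–C bond anti to the side chain; the carbinol epimers do not matter). Burgess reagent then dehydrates F6 by syn-elimination to 12, since only the methyl group carries β-hydrogens.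

3. Step 11. The 1,4-hydroboration must form a tetrasubstituted alkene from a hindered diene. The fallback replaces diene functionalisation by carbonyl olefination; it sets out from 15 and returns at 22. 1,4-Reduction of 15 with LiBH(s-Bu)3 and a protic quench gives the saturated ketone F7. Lithium prop-1-yn-1-olate (from methyl 2,2-dibromopropanoate and t-BuLi) adds to F7, and the β-lactone enolate opens torquoselectively with the bulkier, chain-bearing ring arm rotating outward. This gives the E acrylic acid F8 with the carboxyl cis to the ring CH2; any Z isomer is removed by chromatography. Me3SiCHN2 gives the methyl ester F9, and i-Bu2AlH reduction returns 22.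

## Further compounds

F1 | step 3 | (2R,3R)-2,3-diphenyl-1,4-dioxaspiro[4.5]deca-6,9-dien-8-one | O=C1C=CC2(C=C1)O[C@H](c1ccccc1)[C@@H](c1ccccc1)O2
F2 | step 3 | (2R,3R,6S)-6-[3-(tert-butyldimethylsilyloxy)propyl]-2,3-diphenyl-1,4-dioxaspiro[4.5]dec-9-en-8-one | C1[C@H](CCCO[Si](C)(C)C(C)(C)C)C2(O[C@H](c3ccccc3)[C@@H](c3ccccc3)O2)C=CC1=O
F3 | step 3 | (2R,3R,6S,7S)-6-[3-(tert-butyldimethylsilyloxy)propyl]-7-methyl-2,3-diphenyl-1,4-dioxaspiro[4.5]dec-9-en-8-one | C[C@H]1[C@H](CCCO[Si](C)(C)C(C)(C)C)C2(O[C@H](c3ccccc3)[C@@H](c3ccccc3)O2)C=CC1=O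
F4 | step 3 | (2R,3R,6S,7S)-6-[3-(tert-butyldimethylsilyloxy)propyl]-7-ethenyl-7-methyl-2,3-diphenyl-1,4-dioxaspiro[4.5]dec-9-en-8-one | C=C[C@@]1(C)[C@H](CCCO[Si](C)(C)C(C)(C)C)C2(O[C@H](c3ccccc3)[C@@H](c3ccccc3)O2)C=CC1=O
F5 | step 3 | (2R,3R,6S,7S,8S)-6-[3-(tert-butyldimethylsilyloxy)propyl]-7-ethenyl-7,8-dimethyl-2,3-diphenyl-1,4-dioxaspiro[4.5]dec-9-en-8-ol | C=C[C@@]1(C)[C@H](CCCO[Si](C)(C)C(C)(C)C)C2(O[C@H](c3ccccc3)[C@@H](c3ccccc3)O2)C=C[C@]1(C)O
F6 | step 5 | (5S,6R)-5-[3-(tert-butyldimethylsilyloxy)propyl]-6-(1-hydroxyethyl)-4,4-dimethoxy-6-methylcyclohex-2-en-1-one (both carbinol epimers) | CC(O)[C@@]1(C)[C@H](CCCO[Si](C)(C)C(C)(C)C)C(OC)(OC)C=CC1=O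
F7 | step 11 | (2S,3S,4S)-2-[3-(tert-butyldimethylsilyloxy)propyl]-3-ethenyl-3,4-dimethyl-4-(triethylsilyloxy)cyclohexan-1-one | C=C[C@@]1(C)[C@H](CCCO[Si](C)(C)C(C)(C)C)C(=O)CC[C@]1(C)O[Si](CC)(CC)CC
F8 | step 11 | (2E)-2-[(2R,3S,4S)-2-[3-(tert-butyldimethylsilyloxy)propyl]-3-ethenyl-3,4-dimethyl-4-(triethylsilyloxy)cyclohexylidene]propanoic acid | C=C[C@@]1(C)[C@H](CCCO[Si](C)(C)C(C)(C)C)/C(=C(\C)C(=O)O)CC[C@]1(C)O[Si](CC)(CC)CC
F9 | step 11 | methyl (2E)-2-[(2R,3S,4S)-2-[3-(tert-butyldimethylsilyloxy)propyl]-3-ethenyl-3,4-dimethyl-4-(triethylsilyloxy)cyclohexylidene]propanoate | C=C[C@@]1(C)[C@H](CCCO[Si](C)(C)C(C)(C)C)/C(=C(\C)C(=O)OC)CC[C@]1(C)O[Si](CC)(CC)CC
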